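Cedrane labels, used for every intermediate: C1 quaternary ring-fusion carbon, C2 (bears CHO = C12), C3, C4, C5 ring-fusion CH, C6 CMe2, C7 bridgehead CH, C8 (bears CO2H = C15)=C9, C10 CH–O, C11 CH2; ring A = C1–C2–C3–C4–C5, ring B = C1–C5–C6–C7–C11, ring C = C1–C10–C9–C8–C7–C11.
Retrosynthesis: first the two allyl groups, then both ring A bonds C1–C5 and C2–C3 at once (this also opens ring B and leaves a monocyclic ring C), then the C10 ester, the C10–H bond and C1=C2 (aldol), then C5–C6 (Giese); re-closing C1–C6 to a cyclobutane leads back to (1R)-myrtenal.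
Forward: ring C with C6, C7, C11 and C15 comes intact from myrtenal; oxidation at C10, cyclobutane fragmentation with Giese addition (C3–C5, boron on C5), chloride at C3, aldol condensation (C2, C12), Luche reduction and esterification with a Wittig-derived Z-acid give the cascade substrate; rings B and A then close in one operation, B first, and deallylation ends the route.
Enabling feature: C1 is both the ring-fusion carbon and the β-carbon of the C12 formyl group (C2 its α-carbon), while C3–C4–C5 hang from C6, which sits 1,3 to C1 across C7/C11; a C5 radical therefore closes ring B 5-exo onto the enal C1=C2–CHO, and the C2 enolate so formed closes ring A on the C3 chloride.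
Stereochemistry: C7 from the chiral pool; C10 by Luche reduction anti to the pseudo-axial C7 substituent; C1, C5 and C2 in the cascade (tether, exo placement of the arm, formyl anti to the C10 acyloxy group); the Z-alkene by Wittig olefination.

Key step: step 13

Assumption: 4, 10, 15 and 18 are taken as commercial; 6–9, 11–14 and 21–23 are carried as epimer mixtures at the boron-bearing carbon C5 (11 and 12 also at C1/C2), which is harmless because C5 becomes a planar radical in step 13, and the SMILES leave these centres open.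

Step 1
Reactants: 1 (1R)-(−)-myrtenal
Product: 2 allyl (1R,5S)-6,6-dimethylbicyclo[3.1.1]hept-2-ene-2-carboxylate (allyl myrtenate)
Conditions: 1,4-dimethyl-1,2,4-triazolium iodide (5 mol %), DBU (20 mol %), 3,3',5,5'-tetra-tert-butyldiphenoquinone (1.1 equiv), allyl alcohol (3 equiv), THF, rt
Reagents that add atoms: allyl alcohol, C=CCO
Why: NHC-catalysed oxidative esterification, in which the carbene–enal adduct is oxidised by the diphenoquinone to an acyl azolium that allyl alcohol acylates; no stereocentre is touched.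

Step 2
Reactants: 2 allyl myrtenate
Product: 3 allyl (1R,5S)-6,6-dimethyl-4-oxobicyclo[3.1.1]hept-2-ene-2-carboxylate
Conditions: Rh2(cap)4 (cap = caprolactamate, 1 mol %), t-BuOOH (70 % aq., 5 equiv), K2CO3, CH2Cl2, rt
Reagents that add atoms: tert-butyl hydroperoxide, CC(C)(C)OO
Why: Dirhodium-caprolactamate/peroxide allylic oxidation (peroxyl-radical hydrogen abstraction at the only ring allylic methylene, C10, then collapse of the mixed peroxide to the enone) is established for cycloalkene carboxylates and for the pinene-to-verbenone change, and the α-acyloxy C–H of the allyl ester is deactivated towards the electrophilic peroxyl radical.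

Step 3
Reactants: 3 allyl 4-oxomyrtenate; 4 (E)-3-(4,4,5,5-tetramethyl-1,3,2-dioxaborolan-2-yl)prop-2-enal
Product: 7 allyl (6R)-6-[2-methyl-5-oxo-3-(4,4,5,5-tetramethyl-1,3,2-dioxaborolan-2-yl)pentan-2-yl]-3-oxocyclohex-1-ene-1-carboxylate, via bromo silyl dienol ether 5 (not isolated), via boryl aldehyde silyl dienol ether 6 (not isolated)
Conditions: Me3SiBr (1.1 equiv), CH2Cl2, −40 to 0 °C; evaporate; then 4 (3 equiv), (Me3Si)3SiH (slow addition), Et3B/air, PhMe, 0 °C to rt; aq. citric acid work-up
Reagents that add atoms: none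
Why: O-silylation makes C10 cationic, so the strained C1–C6 cyclobutane bond cleaves to the tertiary bromide and the C1=C10 silyl dienol ether (halosilane cleavage of pinane-type cyclobutyl ketones, steered to this bond by the C8 ester), and silyl-radical bromine abstraction followed by Giese addition of the tertiary C6 radical to the boron-bearing β-carbon of 4 should give 7 after hydrolysis, the dienol ether masking the ring enoate as a competing acceptor and C7 keeping the configuration of 1.

Step 4
Reactants: 7 keto aldehyde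
Product: 8 allyl (6R)-6-[5-hydroxy-2-methyl-3-(4,4,5,5-tetramethyl-1,3,2-dioxaborolan-2-yl)pentan-2-yl]-3-oxocyclohex-1-ene-1-carboxylate
Conditions: NaBH(OAc)3 (1.5 equiv), AcOH (1 equiv), ClCH2CH2Cl, rt
Reagents that add atoms: none
Why: The electron-poor triacetoxyborohydride reduces aldehydes but not ketones, so the enone, both esters and the boronate should survive.

Step 5
Reactants: 8 hydroxy boronate
Product: 9 allyl (6R)-6-[5-chloro-2-methyl-3-(4,4,5,5-tetramethyl-1,3,2-dioxaborolan-2-yl)pentan-2-yl]-3-oxocyclohex-1-ene-1-carboxylate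
Conditions: PPh3, N-chlorosuccinimide, CH2Cl2, 0 °C
Reagents that add atoms: N-chlorosuccinimide, O=C1CCC(=O)N1Cl
Why: Appel-type chlorination (chlorophosphonium activation, SN2 at the primary carbon) installs a leaving group at C3 that is robust enough for the next six steps.

Step 6
Reactants: 9 chloro boronate; 10 2,2-dimethoxyacetaldehyde
Product: 13 allyl (4E,6R)-6-[5-chloro-2-methyl-3-(4,4,5,5-tetramethyl-1,3,2-dioxaborolan-2-yl)pentan-2-yl]-4-(2,2-dimethoxyethylidene)-3-oxocyclohex-1-ene-1-carboxylate, via aldol adduct 11 (not isolated), via aldol mesylate 12 (not isolated)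
Conditions: LiN(iPr)2 (1.1 equiv), THF, −78 °C; 10; then MsCl, Et3N, −78 to 0 °C
Reagents that add atoms: none
Why: Aldol condensation through the kinetic cross-conjugated enolate at C1 and the non-enolisable aldehyde, with mesylation and E1cB elimination giving the thermodynamically preferred E-alkylidene (acetal carbon away from the C10 carbonyl), the γ-proton at C7 staying untouched at −78 °C.

Step 7
Reactants: 13 cross-conjugated dienone
Product: 14 allyl (3S,4E,6R)-6-[5-chloro-2-methyl-3-(4,4,5,5-tetramethyl-1,3,2-dioxaborolan-2-yl)pentan-2-yl]-4-(2,2-dimethoxyethylidene)-3-hydroxycyclohex-1-ene-1-carboxylate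
Conditions: NaBH4, CeCl3·7H2O, MeOH, −78 °C
Reagents that add atoms: none
Why: Luche 1,2-reduction, in which the C7 tert-alkyl group, held pseudo-axial by A(1,2) strain with the C8 ester, shields one face so that hydride should add anti to it and set C10 cis to the C7 side chain (3S), the acetal keeping C12 out of reach of the hydride.

Step 8
Reactants: 15 7-bromoheptan-1-ol
Product: 16 allyl 7-bromoheptyl carbonate
Conditions: allyl chloroformate, pyridine, CH2Cl2, 0 °C
Reagents that add atoms: allyl chloroformate, C=CCOC(=O)Cl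
Why: Acylation of the primary alcohol gives a carbonate that comes off in the same final operation as the allyl ester.

Step 9
Reactants: 16 allyl 7-bromoheptyl carbonate
Product: 17 [7-(allyloxycarbonyloxy)heptyl]triphenylphosphonium bromide
Conditions: PPh3, MeCN, reflux
Reagents that add atoms: triphenylphosphine, c1ccc(cc1)P(c1ccccc1)c1ccccc1
Why: SN2 quaternisation of the primary bromide.

Step 10
Reactants: 17 phosphonium bromide; 18 9-oxononanoic acid
Product: 20 (9Z)-16-(allyloxycarbonyloxy)hexadec-9-enoic acid, via phosphonium ylide 19 (not isolated)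
Conditions: NaN(SiMe3)2 (2.1 equiv), THF, −78 °C to rt; aq. HCl work-up
Reagents that add atoms: none
Why: Wittig olefination of a non-stabilised ylide under lithium-free conditions at low temperature should give the Z-alkene, the second equivalent of base holding the acid as its carboxylate.

Step 11
Reactants: 14 allylic alcohol; 20 Z-acid
Product: 21 allyl (3S,4E,6R)-3-{[(9Z)-16-(allyloxycarbonyloxy)hexadec-9-enoyl]oxy}-6-[5-chloro-2-methyl-3-(4,4,5,5-tetramethyl-1,3,2-dioxaborolan-2-yl)pentan-2-yl]-4-(2,2-dimethoxyethylidene)cyclohex-1-ene-1-carboxylate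
Conditions: N,N'-diisopropylcarbodiimide, DMAP (cat.), CH2Cl2, 0 °C to rt
Reagents that add atoms: none
Why: Steglich esterification acylates the C10 hydroxyl with retention, the acid being activated as O-acylisourea and acylpyridinium.

Step 12
Reactants: 21 acetal boronate
Product: 23 potassium trifluoroborate of the enal: allyl (3S,4E,6R)-3-{[(9Z)-16-(allyloxycarbonyloxy)hexadec-9-enoyl]oxy}-6-[5-chloro-2-methyl-3-(trifluoroboranuidyl)pentan-2-yl]-4-(2-oxoethylidene)cyclohex-1-ene-1-carboxylate potassium salt, via enal boronate 22 (not isolated)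
Conditions: aq. HCl (1 N), THF, 0 °C; then KHF2 (aq.), MeOH, rt
Reagents that add atoms: water, O; potassium hydrogen difluoride, [K+].[F-].F
Why: Mild hydrolysis of the allylic dimethyl acetal unveils the enal, and KHF2 turns the pinacol boronate into the oxidisable trifluoroborate (standard ligand exchange), while esters, carbonate and chloride should survive.

Step 13
Reactants: 23 potassium trifluoroborate
Product: 25 fully protected target (C15 allyl ester, allyl carbonate on the chain hydroxyl, tricycle configured as in the target), via bicyclic potassium enolate 24 (not isolated)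
Conditions: 4CzIPN (2 mol %), KF (2 equiv), DMSO (degassed), 450 nm LEDs, 25 °C
Reagents that add atoms: none
Why: Proposed new method: photoexcited 4CzIPN oxidises the secondary alkyltrifluoroborate to the C5 radical (BF3 leaves and is held as KBF4), the radical adds to C1, the β-carbon of the enal, and the α-formyl radical so formed is reduced by the 4CzIPN radical anion to the potassium enolate 24, whose C2 displaces chloride from C3. The closest known reaction type is the photoredox radical addition–polar cyclization (radical/polar crossover annulation) of alkyltrifluoroborates, silicates or carboxylates with acceptor alkenes that carry a tethered halide or sulfonate, known for three- and four-membered rings, joined here to the photoredox Giese reaction of alkyltrifluoroborates. Ring B (C1–C5–C6–C7–C11) closes by 5-exo-trig radical attack and ring A (C1–C2–C3–C4–C5) by 5-exo-tet enolate alkylation. C1 is set by the tether, since C5 hangs from C6 on C7 and can reach C1 only on the ring face cis to that side chain, C5 by a chair-like transition state that turns the chloroethyl arm exo, cis to C2 and away from the C8=C9–C10 bridge, and C2 in the alkylation, where the formyl group should settle syn to the C11 methylene and anti to the C10 acyloxy group. The step needs 5-exo over 6-endo addition, which the polarity match between the nucleophilic alkyl radical and the enal β-carbon C1 secures, and it needs the radical to ignore the four other alkenes, none of which is both activated and within five atoms of C5. It also needs C-alkylation to outrun protonation, for which the medium is aprotic and KF frees the enolate from BF3, and an enolate that is protonated can re-form only at C2 and close the same ring.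

Step 14
Reactants: 25 protected target
Product: 26 CNP0214056.2 (target)
Conditions: Pd(PPh3)4 (5 mol %), N-methylaniline (4 equiv), THF, 0 °C to rt
Reagents that add atoms: none
Why: Tsuji–Trost deallylation, in which zerovalent palladium ionises the allyl ester and the allyl carbonate (the latter losing CO2) and N-methylaniline traps the allyl groups, the secondary C10 ester being spared because its pseudo-equatorial C–O bond lies almost in the plane of the C8=C9 bond and is shielded.

Compound list
1 | (1R)-(−)-myrtenal, (1R,5S)-6,6-dimethylbicyclo[3.1.1]hept-2-ene-2-carbaldehyde | O=CC1=CC[C@H]2C[C@@H]1C2(C)C | starting material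
2 | allyl (1R,5S)-6,6-dimethylbicyclo[3.1.1]hept-2-ene-2-carboxylate | C=CCOC(=O)C1=CC[C@H]2C[C@@H]1C2(C)C | intermediate
3 | allyl (1R,5S)-6,6-dimethyl-4-oxobicyclo[3.1.1]hept-2-ene-2-carboxylate | C=CCOC(=O)C1=CC(=O)[C@H]2C[C@@H]1C2(C)C | intermediate
4 | (E)-3-(4,4,5,5-tetramethyl-1,3,2-dioxaborolan-2-yl)prop-2-enal | O=C/C=C/B1OC(C)(C)C(C)(C)O1 | starting material
5 | allyl (6S)-6-(2-bromopropan-2-yl)-3-(trimethylsilyloxy)cyclohexa-1,3-diene-1-carboxylate | CC(C)(Br)[C@H]1CC=C(O[Si](C)(C)C)C=C1C(=O)OCC=C | intermediate (not isolated)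
6 | allyl (6R)-6-[2-methyl-5-oxo-3-(pinacolboryl)pentan-2-yl]-3-(trimethylsilyloxy)cyclohexa-1,3-diene-1-carboxylate | O=CCC(B1OC(C)(C)C(C)(C)O1)C(C)(C)[C@H]1CC=C(O[Si](C)(C)C)C=C1C(=O)OCC=C | intermediate (not isolated)
7 | allyl (6R)-6-[2-methyl-5-oxo-3-(pinacolboryl)pentan-2-yl]-3-oxocyclohex-1-ene-1-carboxylate | O=CCC(B1OC(C)(C)C(C)(C)O1)C(C)(C)[C@H]1CCC(=O)C=C1C(=O)OCC=C | intermediate
8 | allyl (6R)-6-[5-hydroxy-2-methyl-3-(pinacolboryl)pentan-2-yl]-3-oxocyclohex-1-ene-1-carboxylate | OCCC(B1OC(C)(C)C(C)(C)O1)C(C)(C)[C@H]1CCC(=O)C=C1C(=O)OCC=C | intermediate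
9 | allyl (6R)-6-[5-chloro-2-methyl-3-(pinacolboryl)pentan-2-yl]-3-oxocyclohex-1-ene-1-carboxylate | ClCCC(B1OC(C)(C)C(C)(C)O1)C(C)(C)[C@H]1CCC(=O)C=C1C(=O)OCC=C | intermediate
10 | 2,2-dimethoxyacetaldehyde | COC(OC)C=O | starting material
11 | aldol adduct, allyl (6R)-6-[5-chloro-2-methyl-3-(pinacolboryl)pentan-2-yl]-4-(1-hydroxy-2,2-dimethoxyethyl)-3-oxocyclohex-1-ene-1-carboxylate (diastereomer mixture) | ClCCC(B1OC(C)(C)C(C)(C)O1)C(C)(C)[C@H]1CC(C(O)C(OC)OC)C(=O)C=C1C(=O)OCC=C | intermediate (not isolated)
12 | methanesulfonate of 11 | ClCCC(B1OC(C)(C)C(C)(C)O1)C(C)(C)[C@H]1CC(C(OS(C)(=O)=O)C(OC)OC)C(=O)C=C1C(=O)OCC=C | intermediate (not isolated)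
13 | allyl (4E,6R)-6-[5-chloro-2-methyl-3-(pinacolboryl)pentan-2-yl]-4-(2,2-dimethoxyethylidene)-3-oxocyclohex-1-ene-1-carboxylate | ClCCC(B1OC(C)(C)C(C)(C)O1)C(C)(C)[C@H]1C/C(=C\C(OC)OC)C(=O)C=C1C(=O)OCC=C | intermediate
14 | allyl (3S,4E,6R)-6-[5-chloro-2-methyl-3-(pinacolboryl)pentan-2-yl]-4-(2,2-dimethoxyethylidene)-3-hydroxycyclohex-1-ene-1-carboxylate | ClCCC(B1OC(C)(C)C(C)(C)O1)C(C)(C)[C@H]1C/C(=C\C(OC)OC)[C@@H](O)C=C1C(=O)OCC=C | intermediate
15 | 7-bromoheptan-1-ol | OCCCCCCCBr | starting material
16 | allyl 7-bromoheptyl carbonate | C=CCOC(=O)OCCCCCCCBr | intermediate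
17 | [7-(allyloxycarbonyloxy)heptyl]triphenylphosphonium bromide | C=CCOC(=O)OCCCCCCC[P+](c1ccccc1)(c1ccccc1)c1ccccc1.[Br-] | intermediate
18 | 9-oxononanoic acid | O=CCCCCCCCC(=O)O | starting material
19 | [7-(allyloxycarbonyloxy)heptylidene]triphenylphosphorane | C=CCOC(=O)OCCCCCCC=P(c1ccccc1)(c1ccccc1)c1ccccc1 | intermediate (not isolated)
20 | (9Z)-16-(allyloxycarbonyloxy)hexadec-9-enoic acid | C=CCOC(=O)OCCCCCC/C=C\CCCCCCCC(=O)O | intermediate
21 | allyl (3S,4E,6R)-3-{[(9Z)-16-(allyloxycarbonyloxy)hexadec-9-enoyl]oxy}-6-[5-chloro-2-methyl-3-(pinacolboryl)pentan-2-yl]-4-(2,2-dimethoxyethylidene)cyclohex-1-ene-1-carboxylate | ClCCC(B1OC(C)(C)C(C)(C)O1)C(C)(C)[C@H]1C/C(=C\C(OC)OC)[C@@H](OC(=O)CCCCCCC/C=C\CCCCCCOC(=O)OCC=C)C=C1C(=O)OCC=C | intermediate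
22 | enal boronate, as 21 with 4-(2-oxoethylidene) in place of the acetal | ClCCC(B1OC(C)(C)C(C)(C)O1)C(C)(C)[C@H]1C/C(=C\C=O)[C@@H](OC(=O)CCCCCCC/C=C\CCCCCCOC(=O)OCC=C)C=C1C(=O)OCC=C | intermediate (not isolated)
23 | potassium trifluoroborate corresponding to 22 | ClCCC([B-](F)(F)F)C(C)(C)[C@H]1C/C(=C\C=O)[C@@H](OC(=O)CCCCCCC/C=C\CCCCCCOC(=O)OCC=C)C=C1C(=O)OCC=C.[K+] | intermediate
24 | bicyclo[3.2.1]octene potassium enolate (C1–C5 bond made, C3 still chlorinated, enolate geometry open) | CC1(C)[C@H]2C[C@@]([C@@H](OC(=O)CCCCCCC/C=C\CCCCCCOC(=O)OCC=C)C=C2C(=O)OCC=C)(C=C[O-])[C@H]1CCCl.[K+] | intermediate (not isolated)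
25 | protected target: C15 allyl ester and chain allyl carbonate of 26 | CC1(C)[C@H]2C[C@@]3([C@@H](OC(=O)CCCCCCC/C=C\CCCCCCOC(=O)OCC=C)C=C2C(=O)OCC=C)[C@@H](C=O)CC[C@@H]13 | intermediate
26 | CNP0214056.2: 10-[(9Z)-16-hydroxyhexadec-9-enoyloxy]-12-oxocedr-8-en-15-oic acid (cedrane labels of the plan, configuration as in the SMILES) | CC1(C)[C@H]2C[C@@]3([C@@H](OC(=O)CCCCCCC/C=C\CCCCCCO)C=C2C(=O)O)[C@@H](C=O)CC[C@@H]13 | target

Total step count: 14. Longest linear sequence: 11 steps (steps 1–7 and 11–14, from 1); the side chain takes steps 8–10.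

Steps most likely to fail

1. Step 13 (proposed new method). The enolate may be protonated, or held by BF3, before it attacks C3, so that the cascade stops after ring B; the alkylation may also give the C2 epimer. Fallback with known reactions, from 23: run the two events separately. A photoredox Giese cyclization with a proton source (4CzIPN, DMSO/H2O, blue LEDs) should give the bicyclic chloro aldehyde F1. A classical intramolecular enolate alkylation (KOtBu, THF, −78 to 0 °C), under which C2 can also equilibrate, then returns to 25.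

2. Step 3. The hindered tertiary radical may be reduced by the silane before it adds to the β-substituted boryl enal, or the tertiary bromide may lose HBr and the ring aromatise. Fallback, from 3: bring in the three carbons with a doubly activated acceptor and put boron on afterwards. Me3SiBr and aqueous work-up give (via 5) the bromo ketone F2. Giese addition to tert-butyl (E)-4-oxobut-2-enoate ((Me3Si)3SiH, AIBN) gives the aldehyde ester F3. NaBH(OAc)3 gives the alcohol F4 and PPh3/N-chlorosuccinimide the chloride F5. TFA cleaves the tert-butyl ester to the acid F6, and N-hydroxyphthalimide with N,N'-diisopropylcarbodiimide gives the redox-active ester F7. Its decarboxylative borylation (B2cat2, DMAc, blue LEDs; then pinacol, Et3N) returns to 9.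

3. Step 7. Hydride may be delivered to the other face of the dienone and give the trans alcohol. Fallback, from 13: the reduction product is then the C10 epimer F8. A Mitsunobu esterification with acid 20 (PPh3, diisopropyl azodicarboxylate, toluene) inverts the carbinol carbon and returns directly to 21.

Further compounds
F1 | step 13 | bicyclic chloro aldehyde (C-protonated form of 24) | CC1(C)[C@H]2C[C@@]([C@@H](OC(=O)CCCCCCC/C=C\CCCCCCOC(=O)OCC=C)C=C2C(=O)OCC=C)(CC=O)[C@H]1CCCl
F2 | step 3 | allyl (6S)-6-(2-bromopropan-2-yl)-3-oxocyclohex-1-ene-1-carboxylate | CC(C)(Br)[C@H]1CCC(=O)C=C1C(=O)OCC=C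
F3 | step 3 | allyl (6R)-6-[3-(tert-butoxycarbonyl)-2-methyl-5-oxopentan-2-yl]-3-oxocyclohex-1-ene-1-carboxylate | O=CCC(C(=O)OC(C)(C)C)C(C)(C)[C@H]1CCC(=O)C=C1C(=O)OCC=C
F4 | step 3 | allyl (6R)-6-[3-(tert-butoxycarbonyl)-5-hydroxy-2-methylpentan-2-yl]-3-oxocyclohex-1-ene-1-carboxylate | OCCC(C(=O)OC(C)(C)C)C(C)(C)[C@H]1CCC(=O)C=C1C(=O)OCC=C
F5 | step 3 | allyl (6R)-6-[3-(tert-butoxycarbonyl)-5-chloro-2-methylpentan-2-yl]-3-oxocyclohex-1-ene-1-carboxylate | ClCCC(C(=O)OC(C)(C)C)C(C)(C)[C@H]1CCC(=O)C=C1C(=O)OCC=C
F6 | step 3 | 2-(2-chloroethyl)-3-[(1R)-2-(allyloxycarbonyl)-4-oxocyclohex-2-en-1-yl]-3-methylbutanoic acid | ClCCC(C(=O)O)C(C)(C)[C@H]1CCC(=O)C=C1C(=O)OCC=C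
F7 | step 3 | N-hydroxyphthalimide ester of F6 | ClCCC(C(=O)ON1C(=O)c2ccccc2C1=O)C(C)(C)[C@H]1CCC(=O)C=C1C(=O)OCC=C
F8 | step 7 | allyl (3R,4E,6R)-6-[5-chloro-2-methyl-3-(pinacolboryl)pentan-2-yl]-4-(2,2-dimethoxyethylidene)-3-hydroxycyclohex-1-ene-1-carboxylate | ClCCC(B1OC(C)(C)C(C)(C)O1)C(C)(C)[C@H]1C/C(=C\C(OC)OC)[C@H](O)C=C1C(=O)OCC=C
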